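Count the reagent.

| setting | elm | alder | cedar | flask |
|---|---|---|---|---|
| substrate | 20 mM | 20 mM | 40 mM | 20 mM |
| reagent | 1.5 equiv | 2.4 equiv | 1.1 equiv | 1.10 equiv |
| remark | run made earlier | run made earlier | run made earlier |  |
| time |  |  |  | 6.0 min |

| run | time / min | substrate / % | product / % |
|---|---|---|---|
| elm | 0.250 | 0 | 27 |
| elm | 0.667 | 0 | 41 |
| elm | 1.33 | 0 | 45 |
| elm | 2.00 | 0 | 49 |
| elm | 3.00 | 0 | 52 |
| elm | 4.00 | 0 | 51 |
| elm | 5.00 | 0 | 49 |
| alder | 0.250 | 2 | 58 |
| alder | 0.667 | 0 | 79 |
| alder | 1.33 | 1 | 87 |
| alder | 2.00 | 1 | 97 |
| alder | 3.00 | 0 | 103 |
| alder | 4.00 | 0 | 97 |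
| alder | 5.00 | 0 | 101 |
| cedar | 0.417 | 0 | 10 |
| cedar | 0.667 | 2 | 15 |
| cedar | 1.33 | 2 | 13 |
| cedar | 2.50 | 6 | 9 |
| cedar | 5.00 | 3 | 14 |

(scatter of a reading: 2 percentage points)

- at 6.0 min, what has stopped the reaction, if anything has (the reagent has run out first / forward and back rates have come level / it is still moving)
- how much of the substrate has reacted by 6.0 min
- how much product there is at 6.0 min, in percent of the substrate charged
- how much intermediate C there is at 6.0 min, in percent of the substrate charged
- amount of product if the flask were left three thousand times as long, in percent of the substrate charged

- the reaction counts as stopped when no species that holds the substrate changes by six tenths of a point or more over the second half of the time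

1. In every run substrate stands within a few points of zero by the first reading, and product then levels off with the reagent charge: elm, at 1.5 equiv, reads 52 % at 3.00 min, and alder, at 2.4 equiv, reads 103 %. So the readings fit one equivalent of reagent turning substrate into intermediate C, and a second turning that into product.

2. The quantity to carry is the excess, the reagent charged beyond one equivalent, as a fraction of the substrate charged: 10.0 % for this flask. In this flask reagent is the limiting reagent, at 1.10 equiv against the two equivalents that full conversion to product takes. In that scheme, once reagent stands at zero, product equals the excess plus the substrate left.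

3. Upper bound: with two reagents per product, the flask's charge allows 55.0 %.

4. Lower bound: with reagent at zero and no substrate left, product equals the excess, 10.0 %.

5. Tightening: cedar has the same equivalents at twice the substrate. Its 5 readings average 2.60 % substrate and 12.2 % product, each mean with a standard error of about 0.89 percentage points. The balance on cedar's mean substrate gives 12.6 % product. So about 12.2 % product is my figure for this flask, provided the substrate level does not move it.

6. Elm's product readings, at the same substrate level, are level within their scatter from 3.00 min, with a larger excess, 50.0 %, and 6.0 min is twice that time. So I expect this flask to have stopped by 6.0 min.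

7. The forecast, its product inside the bracket, reads: the reagent has run out first; 98.5 % reacted; product 11 %; intermediate C 87.5 %; and 11 % product in the long run; it holds that “a 0.10 equiv excess is gone within about 2 minutes”.

8. The flask gives: the reagent has run out first, with reagent at 0 %; 98.3 % reacted; product 12.0 %, and 12.0 % in the long run; intermediate C 43.1 %, beside intermediate D 22.0 % and intermediate E 20.9 %.

    intermediate D ⇌ intermediate E (K = 0.950, k = 0.200 s⁻¹)
    intermediate A → intermediate C (k = 1.40 s⁻¹)
    substrate + reagent → intermediate A (k = 78.0 M⁻¹ s⁻¹)
    intermediate C ⇌ intermediate D (K = 0.510, k = 0.0680 s⁻¹)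
    substrate ⇌ intermediate B (K = 0.170, k = 0.240 s⁻¹)
    reagent + intermediate C → product (k = 4.40 M⁻¹ s⁻¹)

With intermediate B counted beside substrate, the excess plus what is left comes to 12.0 % in this flask, against 12.0 % of product. The neighbour charged with 0.660 equiv falls 34.0 % short of one equivalent, so its balance asks for substrate and intermediate B to equal that shortfall plus its product, 35.5 %. That neighbour ends with reagent at 0 %, product at 1.54 %, and substrate with intermediate B at 35.5 %.

The runs are calculated for substances that don't exist.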